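**Retrosynthetic overview**

1. Feature: the ring is numbered C1 (methylene-bearing carbon) to C11 (free carbinol). The C5 carboxyl is γ to the C7 oxygen and cis to the C4 hydrogen across C4=C5. Acid, regiochemistry and alkene geometry are therefore the result of a syn hydro-carbonylation of a C4≡C5 cycloalkyne delivered from the C7 oxygen, with the γ-lactone as a temporary tether.
2. Target ⇐ C7 acylation, lactone opening, C11 reduction and C1 methylenation ⇐ bridged keto α-alkylidene-γ-butyrolactone ⇐ (Pd, CO) (7S)-7-hydroxy-9,9-dimethylcycloundec-4-yn-11-one.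
3. Cycloundecynone ⇐ Eschenmoser–Tanabe fragmentation of a 6/7-fused epoxy ketone (cleaves C5–C11) ⇐ ring-fused enone from iodine–lithium exchange and intramolecular Stork–Danheiser closure (C10–C11).
4. Cyclisation substrate ⇐ lithiated 1,5-dimethoxycyclohexa-1,4-diene + (S)-epoxide (C5–C6 bond; C7 set by hydrolytic kinetic resolution) ⇐ 2,2-dimethylpent-4-enal.
5. Ring order: six-membered ring (bought) → seven-membered ring (step 7) → eleven-membered ring by fragmentation (step 9) → bridging lactone (step 11) → lactone opened again (step 15).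

Key step: step 11

Remark on the chemistry: ring atoms keep the target numbering in all intermediates. The (S,S)-cobalt salen catalyst is taken to leave the (S)-epoxide, as for other alkyl-substituted terminal epoxides. The alkenyl flank (C1) is taken as the large group in the oxazaborolidine reduction.

**Route**

Step 1
Reactants: 1 2,2-dimethylpent-4-enal
Product: 2 2,2-dimethylpent-4-en-1-ol
Conditions: NaBH4, MeOH, 0 °C
Reagents that add atoms: none
Why: Borohydride reduction of the aldehyde should give the neopentyl alcohol (future C10) without touching the terminal alkene.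

Step 2
Reactants: 2 2,2-dimethylpent-4-en-1-ol
Product: 3 5-iodo-4,4-dimethylpent-1-ene
Conditions: PPh3, I2, imidazole, toluene, 80 °C
Reagents that add atoms: iodine, II
Why: Appel-type iodination, in which heating drives displacement of the alkoxyphosphonium by iodide at the neopentyl carbon without rearrangement.

Step 3
Reactants: 3 5-iodo-4,4-dimethylpent-1-ene
Product: 5 rac-2-(3-iodo-2,2-dimethylpropyl)oxirane, via bromohydrin 4 (not isolated)
Conditions: NBS, DMSO/H2O, 0 °C to rt; then aq NaOH, 0 °C
Reagents that add atoms: water, O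
Why: Bromohydrin formation and base closure epoxidise the terminal alkene without a peracid, which would oxidise the alkyl iodide; either bromohydrin regioisomer closes to the same epoxide.

Step 4
Reactants: 5 rac-2-(3-iodo-2,2-dimethylpropyl)oxirane
Product: 6 (S)-2-(3-iodo-2,2-dimethylpropyl)oxirane
Conditions: (S,S)-N,N'-bis(3,5-di-tert-butylsalicylidene)-1,2-cyclohexanediaminocobalt acetate (trivalent cobalt, 0.5 mol %), H2O (0.55 equiv), THF, 0 °C to rt
Reagents that add atoms: none
Why: Hydrolytic kinetic resolution, in which the cobalt salen catalyst should hydrolyse the (R)-epoxide and leave the (S)-epoxide that carries the future C7 centre; at most half of the material is carried on.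

Step 5
Reactants: 7 1,5-dimethoxycyclohexa-1,4-diene; 6 (S)-2-(3-iodo-2,2-dimethylpropyl)oxirane
Product: 10 tert-butyl{[(2R)-1-(2,6-dimethoxycyclohexa-2,5-dien-1-yl)-5-iodo-4,4-dimethylpentan-2-yl]oxy}dimethylsilane, via lithiated diene 8 (not isolated), via lithium alkoxide 9 (not isolated)
Conditions: 7 (1.1 equiv), t-BuLi (1.0 equiv), THF, −78 °C; HMPA, then 6, −78 to −40 °C; TBSCl, −40 to 0 °C
Reagents that add atoms: tert-butyldimethylsilyl chloride, CC(C)(C)[Si](C)(C)Cl
Why: Deprotonation of 7 at the CH2 flanked by both methoxy-bearing carbons gives a pentadienyl anion that should open the epoxide by SN2 attack at its unsubstituted carbon (forming C5–C6), leaving the C7–O bond and the SN2-inert neopentyl iodide untouched, and silylation in the same flask keeps the alkoxide from displacing that iodide.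

Step 6
Reactants: 10 tert-butyl{[(2R)-1-(2,6-dimethoxycyclohexa-2,5-dien-1-yl)-5-iodo-4,4-dimethylpentan-2-yl]oxy}dimethylsilane
Product: 11 2-[(2R)-2-(tert-butyldimethylsilyloxy)-5-iodo-4,4-dimethylpentyl]-3-methoxycyclohex-2-en-1-one
Conditions: oxalic acid, THF/H2O, 0 °C to rt
Reagents that add atoms: water, O
Why: Mild acid hydrolyses one enol ether and the resulting β,γ-unsaturated ketone moves into conjugation to give the vinylogous ester, which hydrolyses far more slowly, while the silyl ether and the iodide survive.

Step 7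
Reactants: 11 2-[(2R)-2-(tert-butyldimethylsilyloxy)-5-iodo-4,4-dimethylpentyl]-3-methoxycyclohex-2-en-1-one
Product: 14 (8S)-8-(tert-butyldimethylsilyloxy)-6,6-dimethyl-2,3,4,5,6,7,8,9-octahydro-1H-benzo[7]annulen-1-one, via alkyllithium 12 (not isolated), via tertiary alkoxide 13 (not isolated)
Conditions: t-BuLi (2.1 equiv), Et2O/pentane, −78 °C to rt, 0.01 M; then 1 M HCl, THF, 0 °C
Reagents that add atoms: water, O
Why: Iodine–lithium exchange on the primary iodide should outrun attack of tert-butyllithium on the deactivated vinylogous ester carbonyl, the neopentyllithium (helped by the gem-dimethyl group) closes the seven-membered ring by 7-exo-trig 1,2-addition (C10–C11), and acid work-up completes the Stork–Danheiser transposition to the ring-fused enone; conjugate addition–elimination at the methoxy-bearing carbon would give the same enone because the dione unit is symmetrical.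

Step 8
Reactants: 14 (8S)-8-(tert-butyldimethylsilyloxy)-6,6-dimethyl-2,3,4,5,6,7,8,9-octahydro-1H-benzo[7]annulen-1-one
Product: 15 (8S)-8-(tert-butyldimethylsilyloxy)-6,6-dimethyl-4a,9a-epoxydecahydro-1H-benzo[7]annulen-1-one (both cis-epoxide diastereomers)
Conditions: 30% H2O2, NaOH, MeOH, 0 °C to rt
Reagents that add atoms: hydrogen peroxide, OO
Why: Weitz–Scheffer nucleophilic epoxidation of the tetrasubstituted enone; the two epoxide diastereomers need not be separated because both epoxide carbons lose their stereochemistry in the next step.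

Step 9
Reactants: 15 (8S)-8-(tert-butyldimethylsilyloxy)-6,6-dimethyl-4a,9a-epoxydecahydro-1H-benzo[7]annulen-1-one
Product: 17 (7S)-7-(tert-butyldimethylsilyloxy)-9,9-dimethylcycloundec-4-yn-11-one (target numbering), via tosylhydrazone 16 (not isolated)
Conditions: TsNHNH2, AcOH/CH2Cl2 (1:1), −20 °C to rt
Reagents that add atoms: none
Why: Eschenmoser–Tanabe fragmentation, in which the tosylhydrazone opens the epoxide and loss of sulfinate and N2 cleaves the C5–C11 ring-fusion bond to give the C4≡C5 alkyne and the C11 ketone in an eleven-membered ring, the mild acid leaving the silyl ether in place.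

Step 10
Reactants: 17 (7S)-7-(tert-butyldimethylsilyloxy)-9,9-dimethylcycloundec-4-yn-11-one
Product: 18 (7S)-7-hydroxy-9,9-dimethylcycloundec-4-yn-11-one (target numbering)
Conditions: HF·pyridine, THF, 0 °C to rt
Reagents that add atoms: none
Why: Fluoride cleaves the silyl ether under non-basic conditions that avoid alkyne-to-allene isomerisation and aldol chemistry of the ketone, freeing the homopropargylic C7 hydroxyl.

Step 11
Reactants: 18 (7S)-7-hydroxy-9,9-dimethylcycloundec-4-yn-11-one; 19 carbon monoxide
Product: 20 (1E,10S)-8,8-dimethyl-11-oxabicyclo[8.2.1]tridec-1-ene-6,12-dione, that is the (4E,7S)-9,9-dimethyl-11-oxocycloundec-4-ene-5-carboxylic acid lactonised onto the C7 oxygen (target numbering)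
Conditions: PdCl2 (5 mol %), SnCl2 (5 mol %), PPh3 (10 mol %), CO (7 atm), MeCN, 75 °C
Reagents that add atoms: carbon monoxide, [C-]#[O+]
Why: Under CO the C7 hydroxyl adds to a carbonyl ligand on divalent palladium to give an alkoxycarbonylpalladium species held next to the ring alkyne, which inserts syn into the Pd–C(=O) bond so that the carbonyl carbon bonds to C5 and palladium to C4, and protonolysis of the C4–Pd bond with retention leaves the C4 hydrogen cis to the carbonyl (a palladium hydride, CO insertion and lactonisation cycle would lead to the same product). The closest known reaction type is the palladium-catalysed cyclocarbonylation of homopropargylic alcohols bearing internal alkynes to (E)-α-alkylidene-γ-butyrolactones. The one new ring, the lactone O–C(=O)–C5–C6–C7, closes in the 5-exo-dig mode across C5 and C7 of the eleven-membered ring and brings the single new skeletal bond C5–C(=O). No stereocentre is created; the C7 centre from the resolved epoxide takes no part in bond breaking, and the alkene geometry (C3 cis to C6, E) follows from the syn addition. The step needs carbonylation at C5 and not at C4, and the tether from the C7 oxygen secures this, because acyl delivery to C4 would require a six-membered lactone holding a trans double bond. The bent alkyne of the eleven-membered ring, which relaxes to a cis-cycloundecene on insertion, should help the step.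

Step 12
Reactants: 20 (1E,10S)-8,8-dimethyl-11-oxabicyclo[8.2.1]tridec-1-ene-6,12-dione
Product: 23 (1E,10S)-8,8-dimethyl-5-methylidene-11-oxabicyclo[8.2.1]tridec-1-ene-6,12-dione, via Mannich base 21 (not isolated), via methiodide 22 (not isolated)
Conditions: LiN(SiMe3)2, THF, −78 °C; Me2N=CH2 I, −78 to 0 °C; MeI, rt; aq NaHCO3
Reagents that add atoms: dimethylmethyleneammonium iodide (Eschenmoser's salt), C=[N+](C)C.[I-]
Why: Kinetic deprotonation by the bulky amide should occur at the unhindered C1 methylene and not at the neopentyl C10 (and faster than γ-deprotonation of the unsaturated lactone), after which Mannich alkylation, N-methylation and elimination of trimethylamine give the α-methylene ketone.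

Step 13
Reactants: 23 (1E,10S)-8,8-dimethyl-5-methylidene-11-oxabicyclo[8.2.1]tridec-1-ene-6,12-dione
Product: 24 (1E,6S,10S)-6-hydroxy-8,8-dimethyl-5-methylidene-11-oxabicyclo[8.2.1]tridec-1-en-12-one
Conditions: (R)-1-methyl-3,3-diphenyltetrahydro-1H,3H-pyrrolo[1,2-c][1,3,2]oxazaborole (20 mol %), catecholborane, toluene, −78 °C
Reagents that add atoms: none
Why: Corey–Bakshi–Shibata reduction, in which the (R)-oxazaborolidine delivers hydride to the C11 carbonyl face fixed by the α-branched alkenyl flank (C1) as the large group, which should set the (11S)-allylic alcohol, while catecholborane at low temperature spares the lactone and the alkenes.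

Step 14
Reactants: 24 (1E,6S,10S)-6-hydroxy-8,8-dimethyl-5-methylidene-11-oxabicyclo[8.2.1]tridec-1-en-12-one
Product: 25 (1E,6S,10S)-6-(tert-butyldimethylsilyloxy)-8,8-dimethyl-5-methylidene-11-oxabicyclo[8.2.1]tridec-1-en-12-one
Conditions: TBSOTf, 2,6-lutidine, CH2Cl2, −78 °C
Reagents that add atoms: tert-butyldimethylsilyl trifluoromethanesulfonate, CC(C)(C)[Si](C)(C)OS(=O)(=O)C(F)(F)F
Why: Silyl triflate with a hindered base silylates the secondary allylic alcohol, so that C11 stays masked while the C7 oxygen is released and acylated.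

Step 15
Reactants: 25 (1E,6S,10S)-6-(tert-butyldimethylsilyloxy)-8,8-dimethyl-5-methylidene-11-oxabicyclo[8.2.1]tridec-1-en-12-one; 26 3-methylbutanoic anhydride (isovaleric anhydride)
Product: 29 allyl (4E,7S,11S)-11-(tert-butyldimethylsilyloxy)-9,9-dimethyl-1-methylidene-7-(3-methylbutanoyloxy)cycloundec-4-ene-5-carboxylate (target numbering), via potassium carboxylate 27 (not isolated), via hydroxy allyl ester 28 (not isolated)
Conditions: KOH (1.05 equiv), THF/H2O, rt, evaporate; allyl bromide, DMF, 0 °C; then 26, Et3N, DMAP, 0 °C to rt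
Reagents that add atoms: potassium hydroxide, [K+].[OH-]; allyl bromide, C=CCBr; 3-methylbutanoic anhydride, CC(C)CC(=O)OC(=O)CC(C)C
Why: Saponification opens the lactone, O-alkylation of the carboxylate masks the acid under neutral conditions, and immediate DMAP-catalysed acylation of the freed C7 hydroxyl should outrun re-lactonisation, with no stereocentre touched because only acyl C–O bonds are made and broken.

Step 16
Reactants: 29 allyl (4E,7S,11S)-11-(tert-butyldimethylsilyloxy)-9,9-dimethyl-1-methylidene-7-(3-methylbutanoyloxy)cycloundec-4-ene-5-carboxylate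
Product: 30 (4E,7S,11S)-11-(tert-butyldimethylsilyloxy)-9,9-dimethyl-1-methylidene-7-(3-methylbutanoyloxy)cycloundec-4-ene-5-carboxylic acid (target numbering)
Conditions: Pd(PPh3)4 (5 mol %), morpholine, THF, rt
Reagents that add atoms: none
Why: Tsuji–Trost deallylation, in which zerovalent palladium ionises the allyl ester and morpholine traps the allyl group, leaving the isovalerate, the silyl ether and the alkenes untouched.

Step 17
Reactants: 30 (4E,7S,11S)-11-(tert-butyldimethylsilyloxy)-9,9-dimethyl-1-methylidene-7-(3-methylbutanoyloxy)cycloundec-4-ene-5-carboxylic acid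
Product: 31 (4E,7S,11S)-11-hydroxy-9,9-dimethyl-1-methylidene-7-(3-methylbutanoyloxy)cycloundec-4-ene-5-carboxylic acid (target numbering; CNP0400752.1)
Conditions: HF·pyridine, pyridine, THF, 0 °C to rt
Reagents that add atoms: none
Why: Buffered fluoride removes the C11 silyl ether without affecting the ester, the acid or the allylic alcohol, giving the target.

**Compound list**

1 | 2,2-dimethylpent-4-enal | C=CCC(C)(C)C=O | starting material
2 | 2,2-dimethylpent-4-en-1-ol | C=CCC(C)(C)CO | intermediate
3 | 5-iodo-4,4-dimethylpent-1-ene | C=CCC(C)(C)CI | intermediate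
4 | 1-bromo-5-iodo-4,4-dimethylpentan-2-ol (racemic bromohydrin) | OC(CBr)CC(C)(C)CI | intermediate
5 | rac-2-(3-iodo-2,2-dimethylpropyl)oxirane | ICC(C)(C)CC1CO1 | intermediate
6 | (S)-2-(3-iodo-2,2-dimethylpropyl)oxirane | C1[C@@H](O1)CC(C)(C)CI | intermediate
7 | 1,5-dimethoxycyclohexa-1,4-diene | COC1=CCC=C(OC)C1 | starting material
8 | (2,6-dimethoxycyclohexa-2,5-dien-1-yl)lithium | COC1=CCC=C(OC)C1[Li] | intermediate
9 | lithium (2R)-1-(2,6-dimethoxycyclohexa-2,5-dien-1-yl)-5-iodo-4,4-dimethylpentan-2-olate | COC1=CCC=C(OC)C1C[C@@H](O[Li])CC(C)(C)CI | intermediate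
10 | tert-butyl{[(2R)-1-(2,6-dimethoxycyclohexa-2,5-dien-1-yl)-5-iodo-4,4-dimethylpentan-2-yl]oxy}dimethylsilane | COC1=CCC=C(OC)C1C[C@@H](O[Si](C)(C)C(C)(C)C)CC(C)(C)CI | intermediate
11 | 2-[(2R)-2-(tert-butyldimethylsilyloxy)-5-iodo-4,4-dimethylpentyl]-3-methoxycyclohex-2-en-1-one | COC1=C(C[C@@H](O[Si](C)(C)C(C)(C)C)CC(C)(C)CI)C(=O)CCC1 | intermediate
12 | alkyllithium from 11 by iodine–lithium exchange (silyloxy carbon unchanged) | COC1=C(C[C@@H](O[Si](C)(C)C(C)(C)C)CC(C)(C)C[Li])C(=O)CCC1 | intermediate
13 | bicyclic lithium tertiary alkoxide from 1,2-addition (C10–C11 bond formed; carbinol carbon a mixture) | COC1=C2C[C@@H](O[Si](C)(C)C(C)(C)C)CC(C)(C)CC2(O[Li])CCC1 | intermediate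
14 | (8S)-8-(tert-butyldimethylsilyloxy)-6,6-dimethyl-2,3,4,5,6,7,8,9-octahydro-1H-benzo[7]annulen-1-one | O=C1CCCC2=C1C[C@@H](O[Si](C)(C)C(C)(C)C)CC(C)(C)C2 | intermediate
15 | (8S)-8-(tert-butyldimethylsilyloxy)-6,6-dimethyl-4a,9a-epoxydecahydro-1H-benzo[7]annulen-1-one (both cis-epoxide diastereomers) | O=C1CCCC2(O3)C13C[C@@H](O[Si](C)(C)C(C)(C)C)CC(C)(C)C2 | intermediate
16 | p-toluenesulfonylhydrazone of 15 | Cc1ccc(cc1)S(=O)(=O)NN=C1CCCC2(O3)C13C[C@@H](O[Si](C)(C)C(C)(C)C)CC(C)(C)C2 | intermediate
17 | (7S)-7-(tert-butyldimethylsilyloxy)-9,9-dimethylcycloundec-4-yn-11-one (target numbering) | O=C1CCCC#CC[C@@H](O[Si](C)(C)C(C)(C)C)CC(C)(C)C1 | intermediate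
18 | (7S)-7-hydroxy-9,9-dimethylcycloundec-4-yn-11-one (target numbering) | O=C1CCCC#CC[C@@H](O)CC(C)(C)C1 | intermediate
19 | carbon monoxide | [C-]#[O+] | starting material
20 | (1E,10S)-8,8-dimethyl-11-oxabicyclo[8.2.1]tridec-1-ene-6,12-dione (γ-lactone bridging C5 and C7 of the eleven-membered ring) | O=C1CCC/C=C(/C(=O)O2)C[C@@H]2CC(C)(C)C1 | intermediate
21 | C1-(dimethylaminomethyl) ketone (Mannich base of 20; C1 a mixture) | O=C1C(CN(C)C)CC/C=C(/C(=O)O2)C[C@@H]2CC(C)(C)C1 | intermediate
22 | trimethylammonium iodide of 21 | O=C1C(C[N+](C)(C)C)CC/C=C(/C(=O)O2)C[C@@H]2CC(C)(C)C1.[I-] | intermediate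
23 | (1E,10S)-8,8-dimethyl-5-methylidene-11-oxabicyclo[8.2.1]tridec-1-ene-6,12-dione | O=C1C(=C)CC/C=C(/C(=O)O2)C[C@@H]2CC(C)(C)C1 | intermediate
24 | (1E,6S,10S)-6-hydroxy-8,8-dimethyl-5-methylidene-11-oxabicyclo[8.2.1]tridec-1-en-12-one | C=C1CC/C=C(/C(=O)O2)C[C@@H]2CC(C)(C)C[C@@H]1O | intermediate
25 | (1E,6S,10S)-6-(tert-butyldimethylsilyloxy)-8,8-dimethyl-5-methylidene-11-oxabicyclo[8.2.1]tridec-1-en-12-one | C=C1CC/C=C(/C(=O)O2)C[C@@H]2CC(C)(C)C[C@@H]1O[Si](C)(C)C(C)(C)C | intermediate
26 | 3-methylbutanoic anhydride (isovaleric anhydride) | CC(C)CC(=O)OC(=O)CC(C)C | starting material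
27 | potassium (4E,7S,11S)-11-(tert-butyldimethylsilyloxy)-7-hydroxy-9,9-dimethyl-1-methylidenecycloundec-4-ene-5-carboxylate | C=C1CC/C=C(/C(=O)[O-])C[C@@H](O)CC(C)(C)C[C@@H]1O[Si](C)(C)C(C)(C)C.[K+] | intermediate
28 | allyl (4E,7S,11S)-11-(tert-butyldimethylsilyloxy)-7-hydroxy-9,9-dimethyl-1-methylidenecycloundec-4-ene-5-carboxylate | C=C1CC/C=C(/C(=O)OCC=C)C[C@@H](O)CC(C)(C)C[C@@H]1O[Si](C)(C)C(C)(C)C | intermediate
29 | allyl (4E,7S,11S)-11-(tert-butyldimethylsilyloxy)-9,9-dimethyl-1-methylidene-7-(3-methylbutanoyloxy)cycloundec-4-ene-5-carboxylate | C=C1CC/C=C(/C(=O)OCC=C)C[C@@H](OC(=O)CC(C)C)CC(C)(C)C[C@@H]1O[Si](C)(C)C(C)(C)C | intermediate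
30 | (4E,7S,11S)-11-(tert-butyldimethylsilyloxy)-9,9-dimethyl-1-methylidene-7-(3-methylbutanoyloxy)cycloundec-4-ene-5-carboxylic acid | C=C1CC/C=C(/C(=O)O)C[C@@H](OC(=O)CC(C)C)CC(C)(C)C[C@@H]1O[Si](C)(C)C(C)(C)C | intermediate
31 | (4E,7S,11S)-11-hydroxy-9,9-dimethyl-1-methylidene-7-(3-methylbutanoyloxy)cycloundec-4-ene-5-carboxylic acid | C=C1CC/C=C(/C(=O)O)C[C@@H](OC(=O)CC(C)C)CC(C)(C)C[C@@H]1O | target

**Step count**

Total steps: 17. Longest linear sequence: 17 steps, from 2,2-dimethylpent-4-enal (1).

**Steps most likely to fail**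

Step 7 (seven-membered ring closure). What may go wrong: tert-butyllithium may add to the vinylogous ester carbonyl before the iodine–lithium exchange is complete, or the neopentyllithium may be lost to proton transfer or intermolecular addition before the ring closes. The fallback replaces carbonyl addition by cross-coupling. It sets out from 11: saponification of the vinylogous ester (LiOH, THF/H2O, 50 °C) should give the 2-alkylcyclohexane-1,3-dione F1. Triflation (Tf2O, pyridine, CH2Cl2, −78 °C) gives the β-triflyloxy enone F2. Zinc insertion into the neopentyl C–I bond (Zn dust, LiCl, THF, 40 °C) gives the alkylzinc iodide F3. Intramolecular Negishi coupling (Pd(PPh3)4, THF, 50 °C, high dilution) then joins C10 to the triflate-bearing carbon. The neopentylzinc carries no β-hydrogen, so β-hydride elimination cannot compete. The fallback comes back to the route at 14.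

Step 11 (cyclocarbonylation). What may go wrong: the ynol may cycloisomerise to a dihydrofuran by oxypalladation without CO uptake, or carbonylation may stall if the hydroxy ketone rests as a transannular hemiketal. The fallback builds the same syn relationship in stages. It sets out from 18: silylation (ClSiMe2H, Et3N, CH2Cl2, 0 °C) gives the dimethylsilyl ether F4. Intramolecular syn hydrosilylation in the 5-exo-dig mode (Pt2[(CH2=CHSiMe2)2O]3, zerovalent platinum, toluene, rt to 60 °C) places silicon on C5 and hydrogen on C4 on the same side, giving the cyclic alkenylsiloxane F5. Iododesilylation with retention (NIS, (CF3)2CHOH, 0 °C; aqueous KF work-up) gives the (E)-5-iodo-4-en-7-ol F6. Carbonylative lactonisation of this hydroxy vinyl iodide (Pd(PPh3)4, CO 1 atm, K2CO3, MeCN, 60 °C) closes the lactone with retention of the alkene geometry. The fallback comes back to the route at 20.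

Step 13 (C11 reduction). What may go wrong: facial selectivity may be poor, because the macrocyclic exocyclic enone may not present its alkenyl and neopentyl flanks to the oxazaborolidine as clearly different in size. The fallback gives up reagent control. It sets out from 23: Luche reduction (NaBH4, CeCl3·7H2O, MeOH, −78 °C) gives both C11 epimers, which are diastereomers because C7 is fixed and should separate on silica. The unwanted (11R)-allylic alcohol F7 is oxidised back to 23 (MnO2, CH2Cl2, rt) and recycled. The fallback comes back to the route at 24.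

**Further compounds**

F1 | step 7 | 2-[(2R)-2-(tert-butyldimethylsilyloxy)-5-iodo-4,4-dimethylpentyl]cyclohexane-1,3-dione | O=C1CCCC(=O)C1C[C@@H](O[Si](C)(C)C(C)(C)C)CC(C)(C)CI
F2 | step 7 | 2-[(2R)-2-(tert-butyldimethylsilyloxy)-5-iodo-4,4-dimethylpentyl]-3-oxocyclohex-1-en-1-yl trifluoromethanesulfonate | O=C1CCCC(OS(=O)(=O)C(F)(F)F)=C1C[C@@H](O[Si](C)(C)C(C)(C)C)CC(C)(C)CI
F3 | step 7 | alkylzinc iodide from F2 by zinc insertion into the C–I bond | O=C1CCCC(OS(=O)(=O)C(F)(F)F)=C1C[C@@H](O[Si](C)(C)C(C)(C)C)CC(C)(C)C[Zn]I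
F4 | step 11 | (7S)-7-(dimethylsilyloxy)-9,9-dimethylcycloundec-4-yn-11-one (target numbering) | O=C1CCCC#CC[C@@H](O[SiH](C)C)CC(C)(C)C1
F5 | step 11 | cyclic alkenylsiloxane with the O–SiMe2 bridge between C7 and C5, C4=C5 with hydrogen and silicon cis | O=C1CCC/C=C(/[Si]2(C)C)C[C@@H](O2)CC(C)(C)C1
F6 | step 11 | (4E,7S)-7-hydroxy-5-iodo-9,9-dimethylcycloundec-4-en-11-one (target numbering) | O=C1CCC/C=C(/I)C[C@@H](O)CC(C)(C)C1
F7 | step 13 | (1E,6R,10S)-6-hydroxy-8,8-dimethyl-5-methylidene-11-oxabicyclo[8.2.1]tridec-1-en-12-one | C=C1CC/C=C(/C(=O)O2)C[C@@H]2CC(C)(C)C[C@H]1O
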